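Late in epsilon and alpha the question was how much right-handed substrate had been taken while the left-handed substrate ran down, so I carried one number over from cedar.

common to all: left-handed substrate 0.10 M; right-handed substrate 0.10 M

|  | partner | protic impurity | precatalyst | remark | time |
|---|---|---|---|---|---|
| cedar | 0.20 M | 2 mM | 0.20 mM | run made earlier |  |
| epsilon | 0.200 M | 2.00 mM | 0.10 mM |  | 25 min |
| alpha | 0.200 M | 2.00 mM | 0.10 mM |  | 50 min |

cedar run (percent of the left-handed substrate and right-handed substrate together charged)

| time / min | left-handed product / % | right-handed product / % |
|---|---|---|
| 0.250 | 0.2 | 0.2 |
| 0.833 | 1.4 | 0.1 |
| 1.33 | 4.2 | 0.7 |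
| 2.00 | 8.8 | 0.2 |
| 3.00 | 15.9 | 1.2 |
| 4.00 | 24.2 | 2.2 |
| 5.00 | 29.9 | 2.7 |

(each reading ± 0.3 percentage points)

- free catalyst is single-handed; left-handed substrate and right-handed substrate are mirror images of each other, charged as a racemate, each of them at the stated concentration
- what may be going on: partner + protic impurity -> quenched reagent; partner + catalyst intermediate B -> free catalyst + right-handed product; free catalyst -> spent catalyst; precatalyst -> free catalyst; free catalyst + right-handed substrate <-> catalyst intermediate B; partner + catalyst intermediate A -> free catalyst + left-handed product; free catalyst + left-handed substrate <-> catalyst intermediate A
- an excess is below zero if the other one leads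
- no earlier run changes the charge of precatalyst; that part of a forecast is a guess

- which of the two ends with the higher excess of left-handed product over right-handed product in the product ("neither" if they lie within 2 percentage points) (epsilon / alpha / neither)
- excess of left-handed product over right-handed product in the product at the end, epsilon
- excess of left-handed product over right-handed product in the product at the end, alpha

Both substrates compete for one catalyst, which cancels from the ratio of the two rates, and I assumed that this ratio stayed steady through a run. So I took the logarithm of the fraction of left-handed substrate remaining over that of the right-handed substrate remaining, the selectivity factor s, and read it from cedar's last reading as 16.4. The right-handed fraction remaining is then the s-th root of the left-handed one.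

At the start this gives an excess of 88.5%. For the late end I needed L, minus the logarithm of the left-handed fraction. Cedar's slope of L from 3.00 min to 5.00 min was 0.264 /min. I scaled it with precatalyst, which is a guess, and allowed for no catalyst loss. That gave L of 3.30 in epsilon and 6.61 in alpha, and so excesses of 68.2% and 50.2%, with epsilon ahead.

The forecast also named epsilon, but with higher figures of 76% and 67%: “Epsilon therefore likely ends higher.”

The flask gave 62.7% for epsilon and 53.3% for alpha. The observed L was 3.82 in epsilon, above my figure, and 5.51 in alpha, below it, with spent catalyst at 87.5% of the catalyst charged by 50.0 min.

    partner + protic impurity → quenched reagent (k = 16.0 /M/s)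
    partner + catalyst intermediate B → free catalyst + right-handed product (k = 6.50 /M/s)
    free catalyst → spent catalyst (k = 0.00160 /s)
    precatalyst → free catalyst (k = 0.00240 /s)
    free catalyst + right-handed substrate ⇌ catalyst intermediate B (K = 11.0 /M, k = 3800 /M/s)
    partner + catalyst intermediate A → free catalyst + left-handed product (k = 87.0 /M/s)
    free catalyst + left-handed substrate ⇌ catalyst intermediate A (K = 14.0 /M, k = 1000 /M/s)

In epsilon at 6.13 min, partner went to left-handed product 7.8 times as fast as to right-handed product, less than s. At 25.0 min, the s-th root of the 2.2% of left-handed substrate remaining gives 79.2% for the right-handed, and 78% stood there.

In epsilon read at 6.0 min, 52% of the left-handed substrate remained, so s gives 96.1% of the right-handed and an excess of 85.0%. The computed flask gave 82.9%.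

The numbers in the tables are simulated with made-up constants, and the scatter is random.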